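**Strategy.** Everything rests on cutting ring C (C1 carrying the ring B oxygen, C2–H, hydroxyls on C3–C5, C6 carrying the ring D oxygen) into a masked triketide: the 1,3,5-related oxygens on C1, C3 and C5 mark an enol ether, an ester and a ketone. In one operation a γ-Claisen acylation (C6–C5) and a Dieckmann closure (C4–C3) convert an (E)-3,4-bis(aryloxy)but-2-enoate and methyl methoxyacetate into the arene, so both hindered aryl ethers of ring C are made beforehand by substitution at sp3 and vinylic carbon. The precursor carries ring A–B on the enol ether carbon and benzyl-protected ring D on the γ-carbon. The same manoeuvre later builds ring E.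

Key step: step 8

Remark: rings are lettered A to H from the 2,4,6-trihydroxyphenyl end; the target has no stereocentre, so the only stereochemical element of the route is the (E) geometry of the enoates.

Remark: shorthand used in names:
- ABO = 2,6-dimethoxy-4-(2,4,6-trimethoxyphenoxy)phenoxy
- ABCDO = 4-{6-[ABO]-2,3,4-trimethoxyphenoxy}-2,6-dimethoxyphenoxy (oxygen on ring D, between two methoxy groups)
- FGHO = 3,4-dimethoxy-5-[3,4,5-trimethoxy-2-(3,4,5-trimethoxyphenoxy)phenoxy]phenoxy (oxygen on ring F)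

Remark: ring E has the same oxygen pattern as ring C with the roles of the two phenols exchanged, and its ether to ring D is ortho-substituted on all four sides. It is therefore made by repeating the step 8 chemistry (steps 11, 12, 17, 18) rather than by arylation.

**Route**

Step 1
Reactants: 1 syringaldehyde (4-hydroxy-3,5-dimethoxybenzaldehyde)
Product: 2 4-(benzyloxy)-3,5-dimethoxybenzaldehyde
Conditions: BnBr, K2CO3, DMF, 60 °C
Reagents that add atoms: benzyl bromide, BrCc1ccccc1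
Why: Williamson etherification of the only phenol, with the aldehyde inert to carbonate.

Step 2
Reactants: 2 4-(benzyloxy)-3,5-dimethoxybenzaldehyde
Product: 4 4-(benzyloxy)-3,5-dimethoxyphenol, via aryl formate 3 (not isolated)
Conditions: mCPBA, CH2Cl2, 0 °C to rt; NaHCO3 wash; K2CO3 (cat.), MeOH, rt
Reagents that add atoms: mCPBA (3-chloroperbenzoic acid), OOC(=O)c1cccc(Cl)c1
Why: Baeyer–Villiger oxidation in which the electron-rich para-alkoxyaryl group migrates in preference to hydride, followed by methanolysis of the formate.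

Step 3
Reactants: 4 4-(benzyloxy)-3,5-dimethoxyphenol; 5 methyl 4-chloroacetoacetate (methyl 4-chloro-3-oxobutanoate)
Product: 6 methyl 4-[4-(benzyloxy)-3,5-dimethoxyphenoxy]-3-oxobutanoate
Conditions: NaH (2.2 equiv), THF–DMF, 0 °C to rt; dilute HCl
Reagents that add atoms: none
Why: Williamson-type SN2 displacement of the primary chloride by the phenoxide, the second equivalent of NaH holding the keto ester as its enolate so that it does not self-condense.

Step 4
Reactants: 6 methyl 4-[4-(benzyloxy)-3,5-dimethoxyphenoxy]-3-oxobutanoate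
Product: 7 methyl (E)-4-[4-(benzyloxy)-3,5-dimethoxyphenoxy]-3-(tosyloxy)but-2-enoate
Conditions: TsCl, N-methylimidazole, Et3N, MeCN, 0 °C to rt
Reagents that add atoms: 4-toluenesulfonyl chloride, Cc1ccc(cc1)S(=O)(=O)Cl
Why: O-sulfonylation of the β-keto ester enolate under non-chelating amine conditions (N-methylimidazole activates TsCl) should place the tosyloxy group anti to the ester and give the (E)-enol tosylate.

Step 5
Reactants: 8 2,4,6-trimethoxyphenol; 9 4-bromo-2,6-dimethoxybenzaldehyde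
Product: 10 2,6-dimethoxy-4-(2,4,6-trimethoxyphenoxy)benzaldehyde
Conditions: CuI (10 mol %), picolinic acid (20 mol %), K3PO4, DMSO, 90 °C, argon
Reagents that add atoms: none
Why: Ullmann diaryl ether coupling in which the bromide has no ortho substituent and is activated by the para-formyl group, while picolinic acid-ligated copper accommodates the doubly ortho-substituted phenol.

Step 6
Reactants: 10 2,6-dimethoxy-4-(2,4,6-trimethoxyphenoxy)benzaldehyde
Product: 12 2,6-dimethoxy-4-(2,4,6-trimethoxyphenoxy)phenol, via aryl formate 11 (not isolated)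
Conditions: mCPBA, CH2Cl2, 0 °C; NaHCO3 wash; K2CO3 (cat.), MeOH, rt
Reagents that add atoms: mCPBA (3-chloroperbenzoic acid), OOC(=O)c1cccc(Cl)c1
Why: Baeyer–Villiger oxidation with migration of the very electron-rich 2,6-dimethoxy-4-aryloxyphenyl group, then methanolysis of the formate.

Step 7
Reactants: 7 methyl (E)-4-[4-(benzyloxy)-3,5-dimethoxyphenoxy]-3-(tosyloxy)but-2-enoate; 12 2,6-dimethoxy-4-(2,4,6-trimethoxyphenoxy)phenol
Product: 13 methyl (E)-4-[4-(benzyloxy)-3,5-dimethoxyphenoxy]-3-[2,6-dimethoxy-4-(2,4,6-trimethoxyphenoxy)phenoxy]but-2-enoate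
Conditions: Cs2CO3, MeCN, 50 °C, argon
Reagents that add atoms: none
Why: Nucleophilic vinylic substitution by addition–elimination, in which the phenoxide adds to the β-carbon of the sulfonyloxy enoate, the ester-stabilised carbanion expels tosylate, and the more stable (E) enol ether with the aryloxy group anti to the ester should result.

Step 8
Reactants: 13 methyl (E)-4-[4-(benzyloxy)-3,5-dimethoxyphenoxy]-3-[2,6-dimethoxy-4-(2,4,6-trimethoxyphenoxy)phenoxy]but-2-enoate; 14 methyl methoxyacetate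
Product: 16 4-[4-(benzyloxy)-3,5-dimethoxyphenoxy]-5-[2,6-dimethoxy-4-(2,4,6-trimethoxyphenoxy)phenoxy]-2-methoxybenzene-1,3-diol, via keto ester 15 (not isolated)
Conditions: LiN(iPr)2 (2.5 equiv), THF, −78 °C; 14 (3 equiv), −78 to 0 °C; then NaOMe, MeOH, 65 °C; aq. HCl
Reagents that add atoms: none
Why: LiN(iPr)2 removes a γ-hydrogen (allylic, on the carbon bearing the ring D oxygen, held syn to the ester by the (E) geometry) to give the extended dienolate, whose γ-carbon attacks methyl methoxyacetate in a Claisen acylation that forms the C6–C5 bond of ring C and leaves keto ester 15 as its stabilised enolate. Under NaOMe in hot methanol the methoxy-bearing carbon of the ketone then adds, as its enolate, to the enoate ester and expels methoxide (Dieckmann condensation, C4–C3 bond), and the resulting cyclohexenedione enolises twice to the 2-methoxyresorcinol, an irreversible aromatisation that pulls the preceding equilibria forward. The closest known reaction types are the γ-acylation of β-alkoxycrotonate dienolates and the base-mediated Dieckmann or pyranone-to-resorcinol cyclisation of 3,5-dioxo ester equivalents. Ring C closes in a 6-(enolendo)-exo-trig mode, and no stereocentre is created because the only sp3 centre of 15 becomes an aromatic carbon. The step needs γ- over α-acylation, toward which the β-aryloxy donor directs the dienolate as in β-alkoxycrotonates, and C- over O-closure, which is secured because the (E) geometry holds the new ketone chain beside the ester and closure through the enolate oxygen is reversible under methoxide whereas C-closure ends in the aromatic sink.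

Step 9
Reactants: 16 4-[4-(benzyloxy)-3,5-dimethoxyphenoxy]-5-[2,6-dimethoxy-4-(2,4,6-trimethoxyphenoxy)phenoxy]-2-methoxybenzene-1,3-diol
Product: 17 2-(benzyloxy)-5-{6-[ABO]-2,3,4-trimethoxyphenoxy}-1,3-dimethoxybenzene
Conditions: Me2SO4, K2CO3, acetone, reflux
Reagents that add atoms: dimethyl sulfate, COS(=O)(=O)OC
Why: Williamson O-methylation of both phenoxides, the hard electrophile favouring O- over C-methylation of the electron-rich ring.

Step 10
Reactants: 17 2-(benzyloxy)-5-{6-[ABO]-2,3,4-trimethoxyphenoxy}-1,3-dimethoxybenzene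
Product: 18 4-{6-[ABO]-2,3,4-trimethoxyphenoxy}-2,6-dimethoxyphenol (ABCDO–H)
Conditions: H2 (1 atm), Pd/C, EtOAc–MeOH, rt
Reagents that add atoms: none
Why: Catalytic hydrogenolysis cleaves only the benzylic C–O bond and leaves methyl and diaryl ethers untouched.

Step 11
Reactants: 18 ABCDO–H; 5 methyl 4-chloroacetoacetate
Product: 19 methyl 4-(ABCDO)-3-oxobutanoate
Conditions: NaH (2.2 equiv), NaI (cat.), DMF, 0 to 40 °C; dilute HCl
Reagents that add atoms: none
Why: Williamson-type SN2 displacement as in step 3, chosen because attack on a primary chloride is hardly slowed by the two ortho-methoxy groups of the ring D phenoxide, so the fourfold ortho-substituted D–O–E ether is begun at an sp3 carbon.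

Step 12
Reactants: 19 methyl 4-(ABCDO)-3-oxobutanoate
Product: 20 methyl (E)-4-(ABCDO)-3-(tosyloxy)but-2-enoate
Conditions: TsCl, N-methylimidazole, Et3N, MeCN, 0 °C to rt
Reagents that add atoms: 4-toluenesulfonyl chloride, Cc1ccc(cc1)S(=O)(=O)Cl
Why: Amine-mediated O-sulfonylation of the non-chelated β-keto ester enolate as in step 4, expected to give the (E)-enol tosylate.

Step 13
Reactants: 21 3,4,5-trimethoxyphenol; 22 2-bromo-3,4,5-trimethoxybenzaldehyde
Product: 23 3,4,5-trimethoxy-2-(3,4,5-trimethoxyphenoxy)benzaldehyde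
Conditions: CuI (10 mol %), picolinic acid (20 mol %), K3PO4, DMSO, 90 °C, argon
Reagents that add atoms: none
Why: Ullmann diaryl ether coupling in which the ortho-formyl group activates the flanked bromide and the phenol carries no ortho substituent.

Step 14
Reactants: 23 3,4,5-trimethoxy-2-(3,4,5-trimethoxyphenoxy)benzaldehyde
Product: 25 3,4,5-trimethoxy-2-(3,4,5-trimethoxyphenoxy)phenol, via aryl formate 24 (not isolated)
Conditions: mCPBA, CH2Cl2, 0 °C to rt; NaHCO3 wash; K2CO3 (cat.), MeOH, rt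
Reagents that add atoms: mCPBA (3-chloroperbenzoic acid), OOC(=O)c1cccc(Cl)c1
Why: Baeyer–Villiger oxidation with migration of the electron-rich aryl group (ortho-aryloxy, para-methoxy), then methanolysis of the formate.

Step 15
Reactants: 25 3,4,5-trimethoxy-2-(3,4,5-trimethoxyphenoxy)phenol; 26 3-bromo-4,5-dimethoxybenzaldehyde
Product: 27 3,4-dimethoxy-5-[3,4,5-trimethoxy-2-(3,4,5-trimethoxyphenoxy)phenoxy]benzaldehyde
Conditions: CuI (10 mol %), picolinic acid (20 mol %), K3PO4, DMSO, 100 °C, argon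
Reagents that add atoms: none
Why: Ullmann diaryl ether coupling of a phenol and a bromide that each carry a single ortho substituent, a degree of hindrance that picolinic acid-ligated copper tolerates.

Step 16
Reactants: 27 3,4-dimethoxy-5-[3,4,5-trimethoxy-2-(3,4,5-trimethoxyphenoxy)phenoxy]benzaldehyde
Product: 29 3,4-dimethoxy-5-[3,4,5-trimethoxy-2-(3,4,5-trimethoxyphenoxy)phenoxy]phenol (FGHO–H), via aryl formate 28 (not isolated)
Conditions: mCPBA, CH2Cl2, 0 °C to rt; NaHCO3 wash; K2CO3 (cat.), MeOH, rt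
Reagents that add atoms: mCPBA (3-chloroperbenzoic acid), OOC(=O)c1cccc(Cl)c1
Why: Baeyer–Villiger oxidation of a 3,4,5-trioxygenated benzaldehyde, whose para-methoxyaryl group migrates, then methanolysis of the formate.

Step 17
Reactants: 20 methyl (E)-4-(ABCDO)-3-(tosyloxy)but-2-enoate; 29 FGHO–H
Product: 30 methyl (E)-4-(ABCDO)-3-(FGHO)but-2-enoate
Conditions: Cs2CO3, MeCN, 50 °C, argon
Reagents that add atoms: none
Why: Nucleophilic vinylic substitution by addition–elimination as in step 7, here with a phenoxide that has no ortho substituent, again expected to deliver the (E) enol ether.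

Step 18
Reactants: 30 methyl (E)-4-(ABCDO)-3-(FGHO)but-2-enoate; 14 methyl methoxyacetate
Product: 32 4-(ABCDO)-5-(FGHO)-2-methoxybenzene-1,3-diol, via keto ester 31 (not isolated)
Conditions: LiN(iPr)2 (2.5 equiv), THF, −78 °C; 14 (3 equiv), −78 to 0 °C; then NaOMe, MeOH, 65 °C; aq. HCl
Reagents that add atoms: none
Why: The same γ-Claisen acylation and Dieckmann aromatisation as in step 8, now with the ring D oxygen on the γ-carbon and the ring F oxygen on the enol ether carbon, closing ring E in a 6-(enolendo)-exo-trig mode without creating a stereocentre.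

Step 19
Reactants: 32 4-(ABCDO)-5-(FGHO)-2-methoxybenzene-1,3-diol
Product: 33 CNP0309601.0
Conditions: BBr3 (excess), CH2Cl2, −78 °C to rt; H2O; argon throughout
Reagents that add atoms: none
Why: Lewis acid-mediated ether cleavage in which BBr3 coordinates each of the 19 methoxy oxygens and bromide removes the methyl group by SN2, while the diaryl ether bonds are inert and exclusion of air protects the pyrogallol-type product.

**Compound list**

1 | syringaldehyde (4-hydroxy-3,5-dimethoxybenzaldehyde) | COc1cc(C=O)cc(OC)c1O | starting material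
2 | 4-(benzyloxy)-3,5-dimethoxybenzaldehyde | COc1cc(C=O)cc(OC)c1OCc1ccccc1 | intermediate
3 | 4-(benzyloxy)-3,5-dimethoxyphenyl formate | COc1cc(OC=O)cc(OC)c1OCc1ccccc1 | intermediate
4 | 4-(benzyloxy)-3,5-dimethoxyphenol | COc1cc(O)cc(OC)c1OCc1ccccc1 | intermediate
5 | methyl 4-chloroacetoacetate (methyl 4-chloro-3-oxobutanoate) | COC(=O)CC(=O)CCl | starting material
6 | methyl 4-[4-(benzyloxy)-3,5-dimethoxyphenoxy]-3-oxobutanoate | COC(=O)CC(=O)COc1cc(OC)c(OCc2ccccc2)c(OC)c1 | intermediate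
7 | methyl (E)-4-[4-(benzyloxy)-3,5-dimethoxyphenoxy]-3-(tosyloxy)but-2-enoate | COC(=O)/C=C(\COc1cc(OC)c(OCc2ccccc2)c(OC)c1)OS(=O)(=O)c1ccc(C)cc1 | intermediate
8 | 2,4,6-trimethoxyphenol | COc1cc(OC)c(O)c(OC)c1 | starting material
9 | 4-bromo-2,6-dimethoxybenzaldehyde | COc1cc(Br)cc(OC)c1C=O | starting material
10 | 2,6-dimethoxy-4-(2,4,6-trimethoxyphenoxy)benzaldehyde | COc1cc(OC)c(Oc2cc(OC)c(C=O)c(OC)c2)c(OC)c1 | intermediate
11 | 2,6-dimethoxy-4-(2,4,6-trimethoxyphenoxy)phenyl formate | COc1cc(OC)c(Oc2cc(OC)c(OC=O)c(OC)c2)c(OC)c1 | intermediate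
12 | 2,6-dimethoxy-4-(2,4,6-trimethoxyphenoxy)phenol | COc1cc(OC)c(Oc2cc(OC)c(O)c(OC)c2)c(OC)c1 | intermediate
13 | methyl (E)-4-[4-(benzyloxy)-3,5-dimethoxyphenoxy]-3-[2,6-dimethoxy-4-(2,4,6-trimethoxyphenoxy)phenoxy]but-2-enoate | COC(=O)/C=C(\COc1cc(OC)c(OCc2ccccc2)c(OC)c1)Oc1c(OC)cc(Oc2c(OC)cc(OC)cc2OC)cc1OC | intermediate
14 | methyl methoxyacetate | COCC(=O)OC | starting material
15 | methyl (E)-4-[4-(benzyloxy)-3,5-dimethoxyphenoxy]-3-[2,6-dimethoxy-4-(2,4,6-trimethoxyphenoxy)phenoxy]-6-methoxy-5-oxohex-2-enoate (racemic at C4) | COC(=O)/C=C(/Oc1c(OC)cc(Oc2c(OC)cc(OC)cc2OC)cc1OC)C(Oc1cc(OC)c(OCc2ccccc2)c(OC)c1)C(=O)COC | intermediate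
16 | 4-[4-(benzyloxy)-3,5-dimethoxyphenoxy]-5-[2,6-dimethoxy-4-(2,4,6-trimethoxyphenoxy)phenoxy]-2-methoxybenzene-1,3-diol | Oc1cc(Oc2c(OC)cc(Oc3c(OC)cc(OC)cc3OC)cc2OC)c(Oc2cc(OC)c(OCc3ccccc3)c(OC)c2)c(O)c1OC | intermediate
17 | 2-(benzyloxy)-5-{6-[2,6-dimethoxy-4-(2,4,6-trimethoxyphenoxy)phenoxy]-2,3,4-trimethoxyphenoxy}-1,3-dimethoxybenzene | COc1cc(Oc2c(OC)c(OC)c(OC)cc2Oc2c(OC)cc(Oc3c(OC)cc(OC)cc3OC)cc2OC)cc(OC)c1OCc1ccccc1 | intermediate
18 | 4-{6-[2,6-dimethoxy-4-(2,4,6-trimethoxyphenoxy)phenoxy]-2,3,4-trimethoxyphenoxy}-2,6-dimethoxyphenol (ABCDO–H) | Oc1c(OC)cc(Oc2c(OC)c(OC)c(OC)cc2Oc2c(OC)cc(Oc3c(OC)cc(OC)cc3OC)cc2OC)cc1OC | intermediate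
19 | methyl 4-(ABCDO)-3-oxobutanoate | COC(=O)CC(=O)COc1c(OC)cc(Oc2c(OC)c(OC)c(OC)cc2Oc2c(OC)cc(Oc3c(OC)cc(OC)cc3OC)cc2OC)cc1OC | intermediate
20 | methyl (E)-4-(ABCDO)-3-(tosyloxy)but-2-enoate | COC(=O)/C=C(\COc1c(OC)cc(Oc2c(OC)c(OC)c(OC)cc2Oc2c(OC)cc(Oc3c(OC)cc(OC)cc3OC)cc2OC)cc1OC)OS(=O)(=O)c1ccc(C)cc1 | intermediate
21 | 3,4,5-trimethoxyphenol | COc1cc(O)cc(OC)c1OC | starting material
22 | 2-bromo-3,4,5-trimethoxybenzaldehyde | COc1cc(C=O)c(Br)c(OC)c1OC | starting material
23 | 3,4,5-trimethoxy-2-(3,4,5-trimethoxyphenoxy)benzaldehyde | COc1cc(C=O)c(Oc2cc(OC)c(OC)c(OC)c2)c(OC)c1OC | intermediate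
24 | 3,4,5-trimethoxy-2-(3,4,5-trimethoxyphenoxy)phenyl formate | COc1cc(OC=O)c(Oc2cc(OC)c(OC)c(OC)c2)c(OC)c1OC | intermediate
25 | 3,4,5-trimethoxy-2-(3,4,5-trimethoxyphenoxy)phenol | COc1cc(O)c(Oc2cc(OC)c(OC)c(OC)c2)c(OC)c1OC | intermediate
26 | 3-bromo-4,5-dimethoxybenzaldehyde | COc1cc(C=O)cc(Br)c1OC | starting material
27 | 3,4-dimethoxy-5-[3,4,5-trimethoxy-2-(3,4,5-trimethoxyphenoxy)phenoxy]benzaldehyde | COc1cc(C=O)cc(Oc2cc(OC)c(OC)c(OC)c2Oc2cc(OC)c(OC)c(OC)c2)c1OC | intermediate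
28 | 3,4-dimethoxy-5-[3,4,5-trimethoxy-2-(3,4,5-trimethoxyphenoxy)phenoxy]phenyl formate | COc1cc(OC=O)cc(Oc2cc(OC)c(OC)c(OC)c2Oc2cc(OC)c(OC)c(OC)c2)c1OC | intermediate
29 | 3,4-dimethoxy-5-[3,4,5-trimethoxy-2-(3,4,5-trimethoxyphenoxy)phenoxy]phenol (FGHO–H) | COc1cc(O)cc(Oc2cc(OC)c(OC)c(OC)c2Oc2cc(OC)c(OC)c(OC)c2)c1OC | intermediate
30 | methyl (E)-4-(ABCDO)-3-(FGHO)but-2-enoate | COC(=O)/C=C(\COc1c(OC)cc(Oc2c(OC)c(OC)c(OC)cc2Oc2c(OC)cc(Oc3c(OC)cc(OC)cc3OC)cc2OC)cc1OC)Oc1cc(OC)c(OC)c(Oc2cc(OC)c(OC)c(OC)c2Oc2cc(OC)c(OC)c(OC)c2)c1 | intermediate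
31 | methyl (E)-4-(ABCDO)-3-(FGHO)-6-methoxy-5-oxohex-2-enoate (racemic at C4) | COC(=O)/C=C(/Oc1cc(OC)c(OC)c(Oc2cc(OC)c(OC)c(OC)c2Oc2cc(OC)c(OC)c(OC)c2)c1)C(Oc1c(OC)cc(Oc2c(OC)c(OC)c(OC)cc2Oc2c(OC)cc(Oc3c(OC)cc(OC)cc3OC)cc2OC)cc1OC)C(=O)COC | intermediate
32 | 4-(ABCDO)-5-(FGHO)-2-methoxybenzene-1,3-diol | Oc1cc(Oc2cc(OC)c(OC)c(Oc3cc(OC)c(OC)c(OC)c3Oc3cc(OC)c(OC)c(OC)c3)c2)c(Oc2c(OC)cc(Oc3c(OC)c(OC)c(OC)cc3Oc3c(OC)cc(Oc4c(OC)cc(OC)cc4OC)cc3OC)cc2OC)c(O)c1OC | intermediate
33 | CNP0309601.0, 4-(4-{6-[2,6-dihydroxy-4-(2,4,6-trihydroxyphenoxy)phenoxy]-2,3,4-trihydroxyphenoxy}-2,6-dihydroxyphenoxy)-5-{3,4-dihydroxy-5-[3,4,5-trihydroxy-2-(3,4,5-trihydroxyphenoxy)phenoxy]phenoxy}benzene-1,2,3-triol | Oc1cc(O)c(Oc2cc(O)c(Oc3cc(O)c(O)c(O)c3Oc3cc(O)c(Oc4c(Oc5cc(O)c(O)c(Oc6cc(O)c(O)c(O)c6Oc6cc(O)c(O)c(O)c6)c5)cc(O)c(O)c4O)c(O)c3)c(O)c2)c(O)c1 | target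

**Totals**

Total step count: 19.
Longest linear sequence: 13 steps (steps 1, 2, 3, 4, 7, 8, 9, 10, 11, 12, 17, 18, 19).

**Steps most likely to fail**

Step 8. The dienolate may be acylated at the α- instead of the γ-carbon. The open-chain keto ester may also stall before C–C closure, or lose the ring B aryloxy group to methoxide by vinylic exchange. Fallback, setting out from 12 and coming back at 17: ring C is assembled by arylation instead of annulation. Rieche formylation (Cl2CHOCH3, TiCl4, CH2Cl2) of commercial 5-bromo-1,2,3-trimethoxybenzene gives 6-bromo-2,3,4-trimethoxybenzaldehyde F1. Ullmann coupling of 12 with F1 (CuI, picolinic acid, K3PO4, DMSO, 100 °C; the ortho-formyl group activates the bromide) gives 6-(ABO)-2,3,4-trimethoxybenzaldehyde F2. Baeyer–Villiger oxidation with mCPBA gives the aryl formate F3, which K2CO3/MeOH cleaves to 6-(ABO)-2,3,4-trimethoxyphenol F4. A second Ullmann coupling of F4 with 2-(benzyloxy)-5-bromo-1,3-dimethoxybenzene F5 (from commercial 4-bromo-2,6-dimethoxyphenol, BnBr and K2CO3) gives 17, which already carries the three methoxy groups of ring C.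

Step 18. γ-Deprotonation and acylation take place next to the doubly ortho-substituted ring D oxygen and may be slow on this large substrate, so that retro-Claisen cleavage of the open-chain keto ester outruns ring closure. Fallback, setting out from 18 (with 22 and 29 from the route) and coming back at 33: ring E is introduced by arylation. Ullmann coupling of 18 with 22 under forcing conditions (CuI, 2,2,6,6-tetramethylheptane-3,5-dione, Cs2CO3, NMP, 120 °C; the bromide is activated by its ortho-formyl group) gives 2-(ABCDO)-3,4,5-trimethoxybenzaldehyde F6. Baeyer–Villiger oxidation with mCPBA gives the aryl formate F7, and methanolysis gives 2-(ABCDO)-3,4,5-trimethoxyphenol F8. Phenol 29 is converted with Tf2O and pyridine into 3,4-dimethoxy-5-[3,4,5-trimethoxy-2-(3,4,5-trimethoxyphenoxy)phenoxy]phenyl trifluoromethanesulfonate F9. Palladium-catalysed C–O cross-coupling of F8 with F9 (Pd2(dba)3, tBuXPhos, K3PO4, toluene, 100 °C) gives the fully methylated octamer 4-(ABCDO)-5-(FGHO)-1,2,3-trimethoxybenzene F10. BBr3 under the conditions of step 19 then cleaves its 21 methyl ethers to give 33.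

Step 7. The doubly ortho-substituted phenoxide may attack sulfur instead of the β-carbon, transferring the sulfonyl group and returning the keto ester enolate. Fallback, setting out from 4 and coming back at 13: the enol ether is made by conjugate addition to an alkyne instead of substitution on an alkene. Phenol 4 is propargylated (propargyl bromide, K2CO3, acetone) to 2-(benzyloxy)-1,3-dimethoxy-5-(prop-2-yn-1-yloxy)benzene F11. Deprotonation of the alkyne (n-BuLi, THF, −78 °C) and trapping with methyl chloroformate give methyl 4-[4-(benzyloxy)-3,5-dimethoxyphenoxy]but-2-ynoate F12. Base-catalysed oxa-Michael addition of 12 to the unhindered sp carbon of F12 (Cs2CO3 cat., MeCN, 50 °C), followed by equilibration to the conjugated (E) enol ether, gives 13.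

Further compounds
F1 | step 8 | 6-bromo-2,3,4-trimethoxybenzaldehyde | COc1cc(Br)c(C=O)c(OC)c1OC
F2 | step 8 | 6-[2,6-dimethoxy-4-(2,4,6-trimethoxyphenoxy)phenoxy]-2,3,4-trimethoxybenzaldehyde | COc1cc(Oc2c(OC)cc(Oc3c(OC)cc(OC)cc3OC)cc2OC)c(C=O)c(OC)c1OC
F3 | step 8 | 6-[2,6-dimethoxy-4-(2,4,6-trimethoxyphenoxy)phenoxy]-2,3,4-trimethoxyphenyl formate | COc1cc(Oc2c(OC)cc(Oc3c(OC)cc(OC)cc3OC)cc2OC)c(OC=O)c(OC)c1OC
F4 | step 8 | 6-[2,6-dimethoxy-4-(2,4,6-trimethoxyphenoxy)phenoxy]-2,3,4-trimethoxyphenol | COc1cc(Oc2c(OC)cc(Oc3c(OC)cc(OC)cc3OC)cc2OC)c(O)c(OC)c1OC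
F5 | step 8 | 2-(benzyloxy)-5-bromo-1,3-dimethoxybenzene | COc1cc(Br)cc(OC)c1OCc1ccccc1
F6 | step 18 | 2-(ABCDO)-3,4,5-trimethoxybenzaldehyde | COc1cc(C=O)c(Oc2c(OC)cc(Oc3c(OC)c(OC)c(OC)cc3Oc3c(OC)cc(Oc4c(OC)cc(OC)cc4OC)cc3OC)cc2OC)c(OC)c1OC
F7 | step 18 | 2-(ABCDO)-3,4,5-trimethoxyphenyl formate | COc1cc(OC=O)c(Oc2c(OC)cc(Oc3c(OC)c(OC)c(OC)cc3Oc3c(OC)cc(Oc4c(OC)cc(OC)cc4OC)cc3OC)cc2OC)c(OC)c1OC
F8 | step 18 | 2-(ABCDO)-3,4,5-trimethoxyphenol | COc1cc(O)c(Oc2c(OC)cc(Oc3c(OC)c(OC)c(OC)cc3Oc3c(OC)cc(Oc4c(OC)cc(OC)cc4OC)cc3OC)cc2OC)c(OC)c1OC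
F9 | step 18 | 3,4-dimethoxy-5-[3,4,5-trimethoxy-2-(3,4,5-trimethoxyphenoxy)phenoxy]phenyl trifluoromethanesulfonate | COc1cc(OS(=O)(=O)C(F)(F)F)cc(Oc2cc(OC)c(OC)c(OC)c2Oc2cc(OC)c(OC)c(OC)c2)c1OC
F10 | step 18 | 4-(ABCDO)-5-(FGHO)-1,2,3-trimethoxybenzene | COc1cc(Oc2cc(OC)c(OC)c(Oc3cc(OC)c(OC)c(OC)c3Oc3cc(OC)c(OC)c(OC)c3)c2)c(Oc2c(OC)cc(Oc3c(OC)c(OC)c(OC)cc3Oc3c(OC)cc(Oc4c(OC)cc(OC)cc4OC)cc3OC)cc2OC)c(OC)c1OC
F11 | step 7 | 2-(benzyloxy)-1,3-dimethoxy-5-(prop-2-yn-1-yloxy)benzene | COc1cc(OCC#C)cc(OC)c1OCc1ccccc1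
F12 | step 7 | methyl 4-[4-(benzyloxy)-3,5-dimethoxyphenoxy]but-2-ynoate | COC(=O)C#CCOc1cc(OC)c(OCc2ccccc2)c(OC)c1
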